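Should alpha be left to its full time, or stopped earlier if you want the complex with one exchanged? That is the decision, and here is what you have to go on.

| flask | starting complex | incoming ligand | remark | time |
|---|---|---|---|---|
| north | 0.50 M | 1.4 equiv | run made earlier |  |
| south-east | 0.50 M | 2.6 equiv | run made earlier |  |
| north-west | 0.50 M | 3.8 equiv | run made earlier |  |
| alpha | 0.50 M | 1.50 equiv |  | 2.5 min |
| gamma | 0.50 M | 4.00 equiv |  | 2.5 min |
| delta | 0.50 M | 2.00 equiv |  | 2.5 min |

| run | time / s | complex with one exchanged / % | complex with two exchanged / % |
|---|---|---|---|
| north | 20.0 | 18.8 | 0.3 |
| north | 40.0 | 25.5 | 0.4 |
| north | 60.0 | 26.3 | 0.6 |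
| north | 80.0 | 24.6 | 0.5 |
| south-east | 20.0 | 30.3 | 0 |
| south-east | 40.0 | 38.2 | 0.6 |
| south-east | 60.0 | 36.7 | 0.4 |
| south-east | 80.0 | 32.9 | 1.3 |
| north-west | 20.0 | 40.3 | 0.3 |
| north-west | 40.0 | 45.0 | 1.2 |
| north-west | 60.0 | 40.6 | 0.5 |
| north-west | 80.0 | 34.6 | 0.8 |

(readings scatter by 0.5 percentage points)



1. which of these holds the largest part of the starting complex at the end of alpha (starting complex / complex with three exchanged / complex with four exchanged / complex with one exchanged / complex with two exchanged)
2. which of these holds the largest part of the starting complex at the end of gamma (starting complex / complex with three exchanged / complex with four exchanged / complex with one exchanged / complex with two exchanged)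
3. which of these holds the largest part of the starting complex at the end of delta (starting complex / complex with three exchanged / complex with four exchanged / complex with one exchanged / complex with two exchanged)
4. final complex with one exchanged in alpha, as a percentage of the starting complex charged

The readings show neither the starting complex nor where the rest of the material went, so I reckon [complex with one exchanged] and leave the other questions to the flask. Look for the crossing, the moment at which making and using this complex are equal, because [complex with one exchanged] peaks there. The north run reads highest at 60.0 s, with 26.3%, and the south-east and north-west runs at 40.0 s, with 38.2% and 45.0%. Alpha runs to 2.5 min, well beyond those times, so what you need is the fall after the crossing.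

Call it the tail constant: the logarithm of the ratio of two readings past the peak, divided by the time between them. The north-west run, from 45.0% to 34.6% over 40.0 s, gives 0.394 /min. It is a net fall, using minus whatever is still being made.

Start from the nearest run, north, at 24.6% after 80.0 s. Going from 1.4 equiv to 1.50 equiv should add about 0.69 percentage points, judged from the north and south-east readings at that time, and I neglect it. The remaining 70.0 s at the tail constant give 15.5%, less than the 26.3% of the north peak. So if this complex is what you want, stop alpha near the peak, not at its full time. That reckoning tests the stopping time and not the charge, and the highest readings are greater with more ligand: 26.3% at 1.4 equiv, 38.2% at 2.6 equiv and 45.0% at 3.8 equiv.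

The forecast named starting complex for alpha, complex with three exchanged for gamma and complex with three exchanged for delta, with 12% in alpha, holding that “ligand limits the low-equivalent runs”.

Alpha gives 17.9% against my 15.5%. Of the five species asked about, starting complex leads in alpha with 38.3% and in delta with 29.9%, and complex with one exchanged leads in gamma with 18.4%. The scheme that runs is this:

    starting complex + incoming ligand ⇌ leaving ligand + complex with one exchanged (K = 0.570, k = 0.0193 /M/s)
    complex with one exchanged + incoming ligand ⇌ leaving ligand + complex with two exchanged (K = 38.8, k = 7.48 × 10⁻⁴ /M/s)
    complex with two exchanged + incoming ligand ⇌ leaving ligand + complex with three exchanged (K = 2.50, k = 0.0380 /M/s)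
    complex with three exchanged + incoming ligand ⇌ leaving ligand + complex with four exchanged (K = 32.0, k = 0.0435 /M/s)
    complex with one exchanged → side product (k = 0.0126 /s)
    incoming ligand → decomposition product (k = 6.01 × 10⁻⁵ /s)

In alpha at 0.511 min, [complex with one exchanged] is made 2.05 times faster than it is used, while at 2.50 min its making stands at 0.517 of its using, so the crossing lies between those times. Carried from the 17.9% of alpha on to 4.0 min, the tail constant gives 9.91%, and alpha read at that time holds 10.6%.

(The earlier runs and the new flask come from a simulation from invented constants; scatter was added.)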